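## The problem

The target 24 is an achiral macrocyclic diaryl ether. Ring A is a 1,3,5-trisubstituted benzene (C1 hydroxyl, C3 chain, C5 ether oxygen). Ring B is a hydroquinone (C1′ ether oxygen, C2′ hydroxyl, C3′ chain, C5′ hydroxyl). The rings are joined by the ether oxygen and by an unbranched chain of fourteen methylene groups, numbered C1 (at ring B) to C14 (at ring A), which closes a 21-membered ring. There is no stereocentre, so nothing has to be controlled or relayed; any stereocentre or alkene geometry created on the way is transient and may be racemic or mixed. The real tasks are to close a large ring across a bridge that offers no functional group to disconnect at, and to obtain the 1,2,3,5-pattern of ring B with its two different oxygen environments. The free hydroquinone oxidises readily to the quinone and all three oxygenated positions make the arenes electron-rich, so the phenols are best carried as methyl ethers to the last step; the diaryl ether itself is robust. The enabling feature is that C1–C14 are all CH2, so the ring-forming C–C bond can be placed anywhere. If C6 is a carbinol carbon carrying C7=C8 as a pendant vinyl group and C9 is the α-carbon of an ester, the bridge is interrupted by an O–C(=O) unit and the molecule is a macrolactone of the same ring size. A [3,3] shift of its ketene acetal then joins C8 to C9, and the alkene and carboxyl group it leaves behind can be reduced away to bare methylenes.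

## Retrosynthesis

**Phenol unmasking (24 from 23).** The three O–CH3 bonds are cut last. Methyl ethers are preferred to benzyl or silyl ethers because they must survive an amide base, hydrogenation and a radical chain, and because both arene fragments are available already methylated. The forward step must cleave three aryl methyl ethers without touching the diaryl ether.

**Removing the vestiges of the key step (23 from 21 from 20).** Trimethyl ether 23 is traced back by adding a carboxyl group at C9 (acid 21) and then a C6=C7 double bond (acid 20). Neither group is in the target; both are the retron of a sigmatropic shift. Saturation is placed before decarboxylation so that the C9 radical is a plain secondary alkyl radical and not a homoallylic one. The forward steps are a hydrogenation and a reductive decarboxylation.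

**Key disconnection (20 from 17).** The C8–C9 bond is cut and the C6–O bond of an ester is restored, which turns carbocyclic acid 20 into macrolactone 17 of identical ring size. The neighbouring cuts (metathesis, alkylation or cross-coupling within the bridge) all require the new C–C bond and the 21-membered ring to form in the same entropically costly event. Here the ring is already closed through an ester, and the C–C bond forms inside it via the silyl ketene acetal 18. The precursor is simpler in the sense that matters: its ring-forming bond is a C–O bond. The forward reaction needs only enolisation at the single acidic position and a reachable six-membered transition state.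

**Macrolactone opening (17 from 15 from 14).** The lactone C–O bond is cut to give seco acid 15, and its carboxyl group is traced to the methyl ester 14. Ester formation is chosen as the macrocyclising event over diaryl ether formation because activated-ester lactonisation is the more dependable way to close a ring of this size. The forward steps are a saponification and a high-dilution lactonisation.

**Diaryl ether (14 from 9 and 13).** The aryl–oxygen bond on the ring B side is cut, giving bromide 9 and phenol 13. The opposite polarity would require a ring B phenol flanked by a methoxy group, which is harder to obtain and a poorer nucleophile. With the halide on ring B, the pattern of that ring comes from a symmetrical dibromide. The forward reaction is a copper-catalysed coupling of an unhindered phenol with an ortho-methoxy aryl bromide.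

**Ring B fragment (9 from 7 and 8; 7 from 5; 5 from 2 and 3; 2 from 1).** The vinyl carbinol 9 is cut at the C6–C7 bond to aldehyde 7 and vinylmagnesium bromide 8. Aldehyde 7 comes from nitrile 5. The aryl–C1 bond of 5 is cut to the symmetrical dibromide 2 and hex-5-enenitrile 3, joined through the borane 4. Dibromide 2 is the methyl ether of the catalogue phenol 1. Because 2 is symmetrical, the alkyl and aryloxy groups end up flanking the central methoxy group without any aromatic substitution step; the price is a mono-selective coupling.

**Ring A fragment (13 from 10 and 11).** The aryl–C14 bond is cut to 3-bromo-5-methoxyphenol 11 and methyl hept-6-enoate 10, joined through the borane 12. Both are catalogue compounds, and one step delivers the whole fragment with its phenol free for the ether coupling.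

## Roads not taken

Alternative 1: The cut is the ring B bond between C4′ and C5′, so that ring B is built from a four-membered ring. The forward key step is thermolysis of the 4-hydroxycyclobutenone A1. Electrocyclic opening gives a dienylketene, 6π-closure joins the ketene carbon to the vinyl CH2, and tautomerisation gives the free hydroquinone A2. Its merits are that the substitution pattern of ring B is fixed by the connectivity of A1 and owes nothing to arene regiochemistry, that the hydroquinone appears unprotected, and that the step needs no metal. Its weak point for this target is that the step makes ring B only. A2 is still open, and the 21-membered ring would have to be closed afterwards by hydroboration of the terminal alkene and an intramolecular alkyl–aryl coupling onto the ring A bromide, after the hydroquinone has been protected again. The hardest event is thus deferred to a closure less dependable than lactonisation, and A1 needs a mixed aryloxycyclobutenedione and a 2-metallated 1,15-diene, each several steps away. In one respect this road is better: it leaves nothing in the bridge to erase, whereas the chosen plan spends three steps removing an alkene and a carboxyl group. Against that, the chosen plan takes the ring B pattern from a symmetrical catalogue dibromophenol in two steps and closes the large ring by esterification.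

Alternative 2: Three bonds of ring B are cut (C4′–C5′, C2′–C3′ and C1′–C2′), so ring B and the macrocycle are assembled at once. The forward key step heats the alkyne-tethered alkenyl carbene complex A3, (CO)5Cr=C(OMe)CH=CH–OAr. The terminal alkyne and one CO insert, and electrocyclisation gives the macrocyclic 4-methoxyphenol A4. It is the most convergent of the four plans: A4 is one demethylation from the target, against three steps after the key step in the chosen plan, and the two ring B oxygens emerge differentiated. Its weak points are specific to this substrate.
- The β-aryloxy alkenyl carbene is a push–pull system of reduced reactivity, and it can lose aryloxide.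
- The benzannulation must occur intramolecularly across fifteen tether atoms, in competition with intermolecular reaction.
- Tethered alkynes are known to change the regiochemistry of insertion with tether length.
- Chromium is used stoichiometrically.

If it worked, this road would be shorter. The chosen plan sets against it that each of its events is separately dependable or separately replaceable: the ring is closed by lactonisation, the C–C bond forms in a metal-free intramolecular pericyclic step, and a conventional detour exists if that step fails.

Alternative 3: Two bonds of ring A are cut (C5–C6 and C2–C3), so ring A is built last onto a preformed macrocycle. In the forward key step the anion of dimethyl 3-oxopentanedioate A6 adds to the aryloxy-bearing alkyne carbon of the macrocyclic ynone A5. The second methylene then condenses with the ketone, and aromatisation gives the macrocyclic 2-hydroxyisophthalate A7. The merit is that the 1,3,5-pattern of ring A follows from the annulation with no regiochemical ambiguity and without a transition metal. The weak points are three.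
- A5 is a 21-membered ring containing an aryl alkynyl ether conjugated to a ketone, a fragile electrophile for which no reliable macrocyclisation is evident.
- Conjugate addition to a β-aryloxy ynone can go on to expel aryloxide, which would cut the macrocycle open, or to close through oxygen to a pyranone.
- A7 still needs hydrolysis, a double decarboxylation under forcing conditions and demethylation.

This road is no shorter after its key step than the chosen plan and carries more risk before it. Its one advantage, a ring A made to measure, counts for little when ring A can be bought as 3-bromo-5-methoxyphenol.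

Key step: step 9

Remark: the target is achiral; every chiral intermediate (9 and 14–22) is racemic, and each SMILES string shows one enantiomer only.

## Route

Step 1
Reactants: 1 2,6-dibromo-4-methoxyphenol
Product: 2 1,3-dibromo-2,5-dimethoxybenzene
Conditions: MeI, K2CO3, acetone, reflux
Reagents that add atoms: iodomethane, CI
Why: Williamson O-methylation; the two ortho bromines make the phenol acidic and there is no competing nucleophilic site.

Step 2
Reactants: 2 1,3-dibromo-2,5-dimethoxybenzene; 3 hex-5-enenitrile
Product: 5 6-(3-bromo-2,5-dimethoxyphenyl)hexanenitrile, via B-(5-cyanopentyl)-9-BBN 4 (not isolated)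
Conditions: 9-BBN-H, THF, 0 °C to rt; then 2 (3 equiv), PdCl2(dppf), K3PO4 (aq), DMF, 50 °C
Reagents that add atoms: none
Why: Anti-Markovnikov hydroboration of the terminal alkene followed by B-alkyl Suzuki–Miyaura coupling; a threefold excess of the symmetrical dibromide (recoverable) should hold double coupling down, and the nitrile is inert to 9-BBN and to aqueous phosphate at this temperature.

Step 3
Reactants: 5 6-(3-bromo-2,5-dimethoxyphenyl)hexanenitrile
Product: 7 6-(3-bromo-2,5-dimethoxyphenyl)hexanal, via N-aluminated aldimine 6 (not isolated)
Conditions: DIBAL-H (iBu2AlH), CH2Cl2, −78 °C; then 1 M HCl, 0 °C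
Reagents that add atoms: water, O
Why: DIBAL-H adds once to a nitrile to give an aldimine–alane that is stable at low temperature and is hydrolysed to the aldehyde on acidic work-up; the aryl bromide and ethers are not affected.

Step 4
Reactants: 7 6-(3-bromo-2,5-dimethoxyphenyl)hexanal; 8 vinylmagnesium bromide
Product: 9 racemic 8-(3-bromo-2,5-dimethoxyphenyl)oct-1-en-3-ol
Conditions: CH2=CHMgBr, THF, −78 to 0 °C; then cold 1 M HCl
Reagents that add atoms: none
Why: Grignard 1,2-addition to an unhindered aldehyde; the carbinol centre forms without control and a racemate is sufficient because this centre is destroyed in step 9.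

Step 5
Reactants: 10 methyl hept-6-enoate; 11 3-bromo-5-methoxyphenol
Product: 13 methyl 7-(3-hydroxy-5-methoxyphenyl)heptanoate, via B-(6-methoxycarbonylhexyl)-9-BBN 12 (not isolated)
Conditions: 9-BBN-H, THF, 0 °C to rt; then 11, PdCl2(dppf), K3PO4 (aq, 4 equiv), DMF, 60 °C
Reagents that add atoms: none
Why: Hydroboration and B-alkyl Suzuki–Miyaura coupling as in step 2; the extra phosphate holds the phenol as a spectator phenoxide, and the methyl ester tolerates 9-BBN and the mild aqueous base.

Step 6
Reactants: 9 racemic 8-(3-bromo-2,5-dimethoxyphenyl)oct-1-en-3-ol; 13 methyl 7-(3-hydroxy-5-methoxyphenyl)heptanoate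
Product: 14 racemic methyl 7-{3-[3-(6-hydroxyoct-7-en-1-yl)-2,5-dimethoxyphenoxy]-5-methoxyphenyl}heptanoate
Conditions: CuI (10 mol %), picolinic acid (20 mol %), K3PO4, DMSO, 90 °C
Reagents that add atoms: none
Why: Ullmann-type diaryl ether coupling; the phenoxide of 13 should be arylated far faster than the secondary alkoxide of 9, the picolinate-ligated copper catalyst accepts ortho-methoxy aryl bromides, and anhydrous phosphate leaves the methyl ester intact.

Step 7
Reactants: 14 racemic methyl 7-{3-[3-(6-hydroxyoct-7-en-1-yl)-2,5-dimethoxyphenoxy]-5-methoxyphenyl}heptanoate
Product: 15 racemic 7-{3-[3-(6-hydroxyoct-7-en-1-yl)-2,5-dimethoxyphenoxy]-5-methoxyphenyl}heptanoic acid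
Conditions: LiOH, THF/MeOH/H2O, rt; then 1 M HCl to pH 3
Reagents that add atoms: lithium hydroxide, [Li+].[OH-]
Why: Saponification of an unhindered methyl ester by acyl–oxygen cleavage; nothing else in 14 is base-labile.

Step 8
Reactants: 15 racemic 7-{3-[3-(6-hydroxyoct-7-en-1-yl)-2,5-dimethoxyphenoxy]-5-methoxyphenyl}heptanoic acid
Product: 17 racemic 21-membered macrolactone of 15 (ester between the carboxyl group and the C6 hydroxyl; vinyl group exocyclic), via mixed anhydride 16 (not isolated)
Conditions: 2,4,6-trichlorobenzoyl chloride, Et3N, THF, rt; then slow addition to DMAP, toluene, 80 °C, high dilution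
Reagents that add atoms: none
Why: Yamaguchi macrolactonisation; DMAP attacks the unhindered acyl group of 16 and the acylpyridinium is captured by the secondary hydroxyl, slow addition into dilute DMAP favours ring closure over oligomerisation, and a flexible 21-membered ring with a bent diaryl ether hinge should close without transannular strain.

Step 9
Reactants: 17 racemic 21-membered macrolactone
Product: 20 racemic 21-membered carbocyclic acid (CO2H on C9; (E)-alkene C6=C7; ring A 5-methoxy and ring B 2,5-dimethoxy), via silyl ketene acetal 18 (not isolated), via trimethylsilyl ester 19 (not isolated)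
Conditions: TMSCl, Et3N, THF, −78 °C; LDA (LiN(iPr)2), −78 °C to rt, then 65 °C; then 1 M HCl
Reagents that add atoms: none
Why: Proposed new method: LDA removes a proton from the lactone α-CH2 in the presence of TMSCl, and the silyl ketene acetal 18 is a C=C–O–C–C=C array whose [3,3]-sigmatropic shift joins the α-carbon to the vinyl terminus (C9–C8) as the ring C6–O bond breaks; the closest known reaction types are the Ireland–Claisen rearrangement of open-chain allylic esters, its ring-contracting form on macrolides with an endocyclic allylic alkene, and the rearrangement of small and medium vinyl-substituted lactones to cycloalkene carboxylic acids, none of which covers a macrolide with an exocyclic vinyl group. The carbocycle is closed by transposition and not end to end: the ring oxygen and carbonyl carbon move to the periphery while the two vinyl carbons move into the ring, so 21 ring atoms remain and the entropic cost of ring formation was already paid in step 8. The six-membered transition state needs the α-carbon and the carbinol carbon, which are linked the long way round by a 17-atom tether including the diaryl ether, to sit 1,4 across a chair or boat; a tether of that length should span either, whereas small lactones are limited to a boat. The new stereocentre at C9 is set relative to C6 by suprafacial transfer through this transition state and by the ketene acetal geometry, but 17 is racemic and C9 becomes a CH2 group in step 11, so no control is sought. The only selectivity needed is the site of enolisation, which is secured because the lactone α-CH2 is the only acidic C–H in 17; silylation in situ suppresses Claisen condensation and ketene formation from the lithium enolate. The (E)-alkene expected from a chair with the ring B chain equatorial is immaterial since step 10 saturates it. Dilute acid hydrolyses silyl ester 19 to acid 20.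

Step 10
Reactants: 20 racemic 21-membered carbocyclic alkenyl acid
Product: 21 racemic saturated 21-membered carbocyclic acid (CO2H on C9)
Conditions: H2 (1 atm), 10% Pd/C, EtOAc, rt
Reagents that add atoms: none
Why: Heterogeneous catalytic hydrogenation of a disubstituted alkene; aryl methyl ethers and the diaryl ether are not hydrogenolysed under these conditions.

Step 11
Reactants: 21 racemic saturated 21-membered carbocyclic acid
Product: 23 target trimethyl ether (ring A 5-methoxy-1,3-phenylene and ring B 2,5-dimethoxy-1,3-phenylene joined by O and by a tetradecane-1,14-diyl chain), via Barton ester 22 (not isolated)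
Conditions: N-hydroxypyridine-2-thione, DCC, DMAP (cat.), CH2Cl2, rt, dark; then t-BuSH, hν (tungsten lamp), rt
Reagents that add atoms: none
Why: Barton reductive decarboxylation; carbodiimide coupling gives the thiohydroxamate ester, visible light starts a radical chain, and the secondary C9 radical formed on loss of CO2 abstracts hydrogen from the thiol, which removes the last stereocentre.

Step 12
Reactants: 23 target trimethyl ether
Product: 24 target CNP0393720.0 (ring A 5-hydroxy-1,3-phenylene and ring B 2,5-dihydroxy-1,3-phenylene joined by O and by a tetradecane-1,14-diyl chain)
Conditions: BBr3 (excess), CH2Cl2, −78 °C to rt; MeOH quench, aq. Na2S2O4 wash, under argon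
Reagents that add atoms: none
Why: Lewis-acid cleavage of aryl methyl ethers by BBr3 (bromide attacks the methyl group of the boron-complexed ether); the diaryl ether is inert, and work-up under argon with dithionite keeps the hydroquinone from oxidising.

## Compound list

1 | 2,6-dibromo-4-methoxyphenol | COc1cc(Br)c(O)c(Br)c1 | starting material
2 | 1,3-dibromo-2,5-dimethoxybenzene | COc1cc(Br)c(OC)c(Br)c1 | intermediate
3 | hex-5-enenitrile | C=CCCCC#N | starting material
4 | 6-(9-borabicyclo[3.3.1]nonan-9-yl)hexanenitrile | N#CCCCCCB1C2CCCC1CCC2 | intermediate
5 | 6-(3-bromo-2,5-dimethoxyphenyl)hexanenitrile | N#CCCCCCc1cc(OC)cc(Br)c1OC | intermediate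
6 | N-(diisobutylalumino)imine of 6-(3-bromo-2,5-dimethoxyphenyl)hexanal | CC(C)C[Al](CC(C)C)N=CCCCCCc1cc(OC)cc(Br)c1OC | intermediate
7 | 6-(3-bromo-2,5-dimethoxyphenyl)hexanal | O=CCCCCCc1cc(OC)cc(Br)c1OC | intermediate
8 | vinylmagnesium bromide | C=C[Mg]Br | starting material
9 | racemic 8-(3-bromo-2,5-dimethoxyphenyl)oct-1-en-3-ol | COc1cc(Br)c(OC)c(c1)CCCCC[C@H](C=C)O | intermediate
10 | methyl hept-6-enoate | COC(=O)CCCCC=C | starting material
11 | 3-bromo-5-methoxyphenol | COc1cc(O)cc(Br)c1 | starting material
12 | methyl 7-(9-borabicyclo[3.3.1]nonan-9-yl)heptanoate | COC(=O)CCCCCCB1C2CCCC1CCC2 | intermediate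
13 | methyl 7-(3-hydroxy-5-methoxyphenyl)heptanoate | COC(=O)CCCCCCc1cc(O)cc(OC)c1 | intermediate
14 | racemic methyl 7-{3-[3-(6-hydroxyoct-7-en-1-yl)-2,5-dimethoxyphenoxy]-5-methoxyphenyl}heptanoate | COC(=O)CCCCCCc1cc(OC)cc(c1)Oc1cc(OC)cc(c1OC)CCCCC[C@H](C=C)O | intermediate
15 | racemic 7-{3-[3-(6-hydroxyoct-7-en-1-yl)-2,5-dimethoxyphenoxy]-5-methoxyphenyl}heptanoic acid | OC(=O)CCCCCCc1cc(OC)cc(c1)Oc1cc(OC)cc(c1OC)CCCCC[C@H](C=C)O | intermediate
16 | mixed anhydride of 15 with 2,4,6-trichlorobenzoic acid (racemic) | O=C(OC(=O)CCCCCCc1cc(OC)cc(c1)Oc1cc(OC)cc(c1OC)CCCCC[C@H](C=C)O)c1c(Cl)cc(Cl)cc1Cl | intermediate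
17 | racemic 21-membered macrolactone of 15 (lactone oxygen on C6, exocyclic vinyl group, three methyl ethers) | COc1cc2cc(c1)Oc1cc(OC)cc(c1OC)CCCCC[C@H](C=C)OC(=O)CCCCCC2 | intermediate
18 | trimethylsilyl ketene acetal of 17 (racemic; ketene acetal geometry not controlled) | COc1cc2cc(c1)Oc1cc(OC)cc(c1OC)CCCCC[C@H](C=C)OC(O[Si](C)(C)C)=CCCCCC2 | intermediate
19 | trimethylsilyl ester of 20 (racemic) | COc1cc2cc(c1)Oc1cc(OC)cc(c1OC)CCCCC/C=C/C[C@H](C(=O)O[Si](C)(C)C)CCCCC2 | intermediate
20 | racemic 21-membered carbocyclic acid: chain from ring B C1–C5 methylene, (E)-C6=C7, C8 methylene, C9 bearing CO2H, C10–C14 methylene; three methyl ethers | COc1cc2cc(c1)Oc1cc(OC)cc(c1OC)CCCCC/C=C/C[C@H](C(=O)O)CCCCC2 | intermediate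
21 | racemic saturated 21-membered carbocyclic acid (CO2H on C9; three methyl ethers) | COc1cc2cc(c1)Oc1cc(OC)cc(c1OC)CCCCCCCC[C@H](C(=O)O)CCCCC2 | intermediate
22 | 2-thioxopyridin-1(2H)-yl ester (Barton ester) of 21 (racemic) | COc1cc2cc(c1)Oc1cc(OC)cc(c1OC)CCCCCCCC[C@H](C(=O)On1ccccc1=S)CCCCC2 | intermediate
23 | target trimethyl ether (ring A 5-methoxy, ring B 2,5-dimethoxy, tetradecane-1,14-diyl bridge) | COc1cc2cc(c1)Oc1cc(OC)cc(c1OC)CCCCCCCCCCCCCC2 | intermediate
24 | CNP0393720.0 (ring A 5-hydroxy, ring B 2,5-dihydroxy, tetradecane-1,14-diyl bridge) | Oc1cc2cc(c1)Oc1cc(O)cc(c1O)CCCCCCCCCCCCCC2 | target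

## Step count and least certain steps

Total: 12 steps. Longest linear sequence: 11 steps (steps 1–4, then 6–12); step 5 is the one-step side branch.

**Step 9 (key step, proposed new method).** The thermal shift of 18 may be slower than loss or migration of the silyl group if the tethered transition state is strained, which would return lactone 17; the lithium enolate may also fragment to a ketene before it is silylated. The fallback uses only known reactions and avoids both the lactone and the rearrangement. It sets out from ester 14. DIBAL-H at −78 °C should reduce the ester to the hydroxy aldehyde F1, and Wittig methylenation (Ph3P=CH2) should give the diene alcohol F2. Ring-closing metathesis with the second-generation Grubbs catalyst RuCl2(=CHPh)(H2IMes)(PCy3) at high dilution should form the C7=C8 bond and give the macrocyclic allylic alcohol F3. Hydrogenation over Pd/C should give the saturated alcohol F4. Barton–McCombie deoxygenation through the S-methyl xanthate F5 (NaH, CS2, MeI; then Bu3SnH, AIBN) should return to the route at 23.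

**Step 6.** The free allylic hydroxyl may be arylated or may transesterify with the methyl ester under hot base, and oxidative addition into the electron-rich, ortho-substituted bromide may be slow enough for protodebromination to compete. The fallback masks the carbinol so that more forcing conditions can be used. It sets out from 9, which is silylated (TBSCl, imidazole) to the silyl ether F6. Coupling of F6 with 13 (CuI, N,N-dimethylglycine, Cs2CO3, dioxane, 105 °C) should give the protected diaryl ether F7, and Bu4NF should return to the route at 14.

**Step 2.** Double coupling of the dibromide and loss of material in separating the product from excess 2 are the likely problems. The fallback replaces statistical control with halogen differentiation. It sets out from 2. Mono bromine–lithium exchange (n-BuLi, 1 equiv, THF, −78 °C) and an iodine quench should give 1-bromo-3-iodo-2,5-dimethoxybenzene F8. F8 should couple with borane 4 at the iodide only, at room temperature, and return to the route at 5.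

**Step 8.** Intermolecular acylation leading to the cyclic dimer and oligomers is the usual failure of a macrolactonisation. The fallback activates the hydroxyl group and not the carboxyl group. It sets out from 15 and uses Mitsunobu macrolactonisation (PPh3, diisopropyl azodicarboxylate, toluene, high dilution), in which the carboxylate displaces the activated carbinol with inversion. Inversion is harmless because the centre is racemic, and the fallback returns to the route at 17 without any new intermediate.

## Further compounds

F1 | step 9 | racemic 7-{3-[3-(6-hydroxyoct-7-en-1-yl)-2,5-dimethoxyphenoxy]-5-methoxyphenyl}heptanal | O=CCCCCCCc1cc(OC)cc(c1)Oc1cc(OC)cc(c1OC)CCCCC[C@H](C=C)O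
F2 | step 9 | racemic 8-{2,5-dimethoxy-3-[3-methoxy-5-(oct-7-en-1-yl)phenoxy]phenyl}oct-1-en-3-ol | C=CCCCCCCc1cc(OC)cc(c1)Oc1cc(OC)cc(c1OC)CCCCC[C@H](C=C)O
F3 | step 9 | racemic 21-membered carbocyclic allylic alcohol (OH on C6, (E)-C7=C8, three methyl ethers) | COc1cc2cc(c1)Oc1cc(OC)cc(c1OC)CCCCC[C@@H](O)/C=C/CCCCCC2
F4 | step 9 | racemic saturated 21-membered carbocyclic alcohol (OH on C6, three methyl ethers) | COc1cc2cc(c1)Oc1cc(OC)cc(c1OC)CCCCC[C@@H](O)CCCCCCCC2
F5 | step 9 | S-methyl xanthate of F4 (racemic) | COc1cc2cc(c1)Oc1cc(OC)cc(c1OC)CCCCC[C@@H](OC(=S)SC)CCCCCCCC2
F6 | step 6 | racemic tert-butyl{[8-(3-bromo-2,5-dimethoxyphenyl)oct-1-en-3-yl]oxy}dimethylsilane | COc1cc(Br)c(OC)c(c1)CCCCC[C@H](C=C)O[Si](C)(C)C(C)(C)C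
F7 | step 6 | tert-butyldimethylsilyl ether of 14 (racemic) | COC(=O)CCCCCCc1cc(OC)cc(c1)Oc1cc(OC)cc(c1OC)CCCCC[C@H](C=C)O[Si](C)(C)C(C)(C)C
F8 | step 2 | 1-bromo-3-iodo-2,5-dimethoxybenzene | COc1cc(Br)c(OC)c(I)c1
F0 | step 8 | none | none
A1 | alternative 1 | 3-(3-bromo-5-methoxyphenoxy)-4-(hexadeca-1,15-dien-2-yl)-4-hydroxycyclobut-2-en-1-one | C=CCCCCCCCCCCCCC(=C)C1(O)C(Oc2cc(Br)cc(OC)c2)=CC1=O
A2 | alternative 1 | 2-(3-bromo-5-methoxyphenoxy)-6-(tetradec-13-en-1-yl)benzene-1,4-diol | COc1cc(Br)cc(c1)Oc1cc(O)cc(CCCCCCCCCCCCC=C)c1O
A3 | alternative 2 | pentacarbonyl{(2E)-3-[3-(hexadec-15-yn-1-yl)-5-methoxyphenoxy]-1-methoxyprop-2-en-1-ylidene}chromium | COC(/C=C/Oc1cc(OC)cc(CCCCCCCCCCCCCCC#C)c1)=[Cr](=C=O)(=C=O)(=C=O)(=C=O)=C=O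
A4 | alternative 2 | macrocyclic 4-methoxyphenol (target with the ring A hydroxyl and the remote ring B hydroxyl as methyl ethers) | COc1cc2cc(c1)Oc1cc(OC)cc(c1O)CCCCCCCCCCCCCC2
A5 | alternative 3 | 21-membered macrocyclic aryloxy ynone (ring B 2,5-dimethoxy; O–C≡C–C(=O) unit closing the tetradecamethylene bridge) | O=C1C#COc2cc(OC)cc(c2OC)CCCCCCCCCCCCCC1
A6 | alternative 3 | dimethyl 3-oxopentanedioate | COC(=O)CC(=O)CC(=O)OC
A7 | alternative 3 | macrocyclic dimethyl 2-hydroxyisophthalate (target skeleton, ring B dimethyl ether, two ester groups flanking the ring A hydroxyl) | COC(=O)c1c(O)c(C(=O)OC)c2cc1Oc1cc(OC)cc(c1OC)CCCCCCCCCCCCCC2
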